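**Plan**

1. Locants: phthalide numbering for the lower unit (C1 carbonyl, O2, C3, C3a, C4–C7, C7a, C8 = first side-chain carbon; ring A = C3a–C7a), primed locants for the upper unit (ring B); the cyclobutane is C6–C7–C3a′–C7a′.
2. Retrosynthesis: the lower C3=C8 olefin is traced back to a C3–H butyl lactone; the cyclobutane is cut at C6–C7a′ and C7–C3a′ into (Z)-ligustilide and (S)-senkyunolide A; ring A and the butenolide of that monomer are cut together at C3a=C7a and C6=C7; then the ester C1–O2 and the bond C3–C3a.
3. Enabling feature: in ring A the saturated C4–C5 unit bridges C3a and C6 while C7a–C7 lies between them at the diene level of the monomer, which is the retron of inserting the two alkyne carbons of an O2–C1-tethered propiolate into the C3a=C6 double bond of a cyclobutene.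
4. Forward: cyclobutanone → cyclobutenyl ketone → (S)-carbinol → propiolate → one metathesis cascade closes butenolide and cyclohexadiene → one part is desaturated to (Z)-ligustilide → cross [2+2] photocycloaddition builds the cyclobutane with both quaternary carbons → final C3=C8 desaturation.
5. Stereochemistry: C3 is set by CBS reduction and carried through the key step; it biases the facial sense of the photocycloaddition that sets C6, C7, C3a′ and C7a′ and turns the two senses into separable diastereomers; it is then erased. The cis ring fusions come from suprafacial addition, and both Z enol-lactone olefins are the thermodynamic isomers.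

Key step: step 5

Remark: it is assumed that direct excitation of the ligustilide chromophore gives access to the head-to-tail [2+2] mode between its C3a′=C7a′ bond and the C6=C7 bond of a dihydrophthalide, with the lactone stacked over ring A, since the target is formally that adduct.

**Route**

Step 1
Reactants: 1 cyclobutanone
Product: 2 cyclobutanone 2,4,6-triisopropylbenzenesulfonylhydrazone
Conditions: 2,4,6-triisopropylbenzenesulfonohydrazide (1.0 equiv), MeOH, cat. HCl, 0 °C → rt
Reagents that add atoms: 2,4,6-triisopropylbenzenesulfonohydrazide CC(C)c1cc(C(C)C)c(S(=O)(=O)NN)c(C(C)C)c1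
Why: Hydrazone formation from an unhindered ketone and a sulfonylhydrazide is reliable and installs the leaving group for the Shapiro reaction; no stereocentre is formed.

Step 2
Reactants: 2 cyclobutanone 2,4,6-triisopropylbenzenesulfonylhydrazone; 3 N-methoxy-N-methylpentanamide
Product: 5 1-(cyclobut-1-en-1-yl)pentan-1-one, via cyclobut-1-en-1-yllithium 4 (not isolated)
Conditions: n-BuLi (2.05 equiv), THF, −78 °C → 0 °C (N2 evolution); then 3, −78 °C → 0 °C; aq. NH4Cl
Reagents that add atoms: none
Why: The Shapiro reaction (double deprotonation, loss of sulfinate and N2) should give the alkenyllithium, and its acylation by the Weinreb amide stops at the ketone because the chelated tetrahedral adduct survives until work-up; no stereocentre is formed.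

Step 3
Reactants: 5 1-(cyclobut-1-en-1-yl)pentan-1-one
Product: 6 (S)-1-(cyclobut-1-en-1-yl)pentan-1-ol
Conditions: (R)-2-methyl-CBS-oxazaborolidine (15 mol%), catecholborane (1.5 equiv), toluene, −78 °C; then MeOH, aq. NaHCO3
Reagents that add atoms: none
Why: In this Corey–Bakshi–Shibata reduction the α-branched cyclobutenyl group acts as the large substituent and the n-butyl group as the small one, so the (R)-catalyst should deliver hydride to the face that gives the (S)-carbinol (the later C3), while catecholborane at low temperature avoids hydroboration of the strained olefin.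

Step 4
Reactants: 6 (S)-1-(cyclobut-1-en-1-yl)pentan-1-ol; 7 prop-2-ynoic acid
Product: 8 (S)-1-(cyclobut-1-en-1-yl)pentyl prop-2-ynoate
Conditions: DCC (1.1 equiv), DMAP (5 mol%), CH2Cl2, −20 °C → 0 °C
Reagents that add atoms: none
Why: Steglich esterification acylates the alcohol oxygen without touching the C–O bond of the stereocentre, so the S configuration is retained, and low temperature with little DMAP limits conjugate addition to the ynoate.

Step 5
Reactants: 8 (S)-1-(cyclobut-1-en-1-yl)pentyl prop-2-ynoate
Product: 9 (S)-3-butyl-4,5-dihydro-2-benzofuran-1(3H)-one ((S)-senkyunolide A)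
Conditions: second-generation Hoveyda–Grubbs catalyst [RuCl2(H2IMes)(=CH-C6H4-2-OiPr)] (5–10 mol%), ethylene (1 atm), toluene (0.01 M), 70 °C
Reagents that add atoms: none
Why: Tandem ring-opening/ring-closing enyne metathesis: the ruthenium methylidene adds to the terminal alkyne and places the carbene on C7a, this carbene engages the tethered cyclobutene C3a=C6 so that C3a=C7a forms while the four-membered ring opens to a new alkylidene on C6, and that alkylidene closes onto the C7 vinyl group to form C6=C7 and return the methylidene. The closest known reaction type is the ring-opening/ring-closing enyne metathesis of cycloalkene-ynes, in which an alkyne tethered to the olefinic carbon of a small cycloalkene is inserted as a two-carbon unit into the ring double bond. The butenolide closes by five-membered carbene–olefin metathesis (exo to the O2–C1 ester tether), and the cyclohexadiene closes by six-membered ring-closing metathesis, which amounts to a two-carbon expansion of the cyclobutene. No new stereocentre is formed and the C3 carbinol centre is not involved, so its S configuration is carried into 9. The step needs C7a to bond to C3a and not to C6, and needs ring closure to win over alkyne oligomerisation; the three-atom ester tether allows only the five-membered closure, relief of cyclobutene strain drives the ring opening, and ethylene with high dilution keeps the carbene as the methylidene and funnels ethylene-capped diene-yne and triene intermediates to the same product.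

Step 6
Reactants: 9 (S)-3-butyl-4,5-dihydro-2-benzofuran-1(3H)-one (one part of the material)
Product: 12 (Z)-3-butylidene-4,5-dihydro-2-benzofuran-1(3H)-one ((Z)-ligustilide), via silyloxyfuran 10 (not isolated), via bromolactone 11 (not isolated)
Conditions: TBSOTf (1.1 equiv), Et3N (1.3 equiv), CH2Cl2, −78 → 0 °C; NBS (1.05 equiv), −78 °C; Et3N (3 equiv), −78 °C → rt
Reagents that add atoms: none
Why: Soft enolisation of the butenolide gives the 2-silyloxyfuran, vinylogous silyl enol ether bromination takes place at the γ-carbon C3, and the tertiary allylic bromide loses HBr toward C8 (the only β-hydrogens) to give the conjugated enol lactone as the thermodynamically preferred Z isomer, the C3 stereocentre being erased on purpose in this part of the material.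

Step 7
Reactants: 12 (Z)-ligustilide; 9 (S)-senkyunolide A
Product: 13 (3S,6S,7R,3a′R,7a′S)-3,8-dihydro-(Z′)-6.7a′,7.3a′-diligustilide
Conditions: hν (365 nm LED), degassed cyclohexane, 12 at 0.02 M with 9 at 0.1 M (fivefold excess, the unreacted part is recovered), 10 °C; chromatography on silica
Reagents that add atoms: none
Why: In this [2+2] photocycloaddition, which joins the two partners with no loss of atoms, 12 should be excited selectively (its trienyl lactone chromophore should reach 365 nm while the dienyl lactone 9 should be transparent there) and its C3a′=C7a′ bond should add suprafacially to the C6=C7 bond of 9 in the head-to-tail orientation with the lactone of 12 stacked over ring A, which gives both cis ring fusions, while attack on the face of 9 opposite to its C3 butyl group sets C6, C7, C3a′ and C7a′ in the absolute sense shown, the other adducts being diastereomers or constitutional isomers that are removed on silica.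

Step 8
Reactants: 13 (3S,6S,7R,3a′R,7a′S)-3,8-dihydro-(Z′)-6.7a′,7.3a′-diligustilide
Product: 16 (6S,7R,3a′R,7a′S)-(Z,Z′)-6.7a′,7.3a′-diligustilide (target), via dimer silyloxyfuran 14 (not isolated), via dimer bromolactone 15 (not isolated)
Conditions: TBSOTf (1.1 equiv), Et3N (1.3 equiv), CH2Cl2, −78 → 0 °C; NBS (1.0 equiv), −78 °C; Et3N (3 equiv), −78 °C → rt
Reagents that add atoms: none
Why: The same γ-bromination and dehydrobromination as in step 6 should be selective because only the lower butenolide has an enolisable γ-hydrogen (the upper lactone has a quaternary α-carbon and its enol-lactone olefin is far less nucleophilic than the silyloxyfuran), so C3 is removed as a stereocentre, C6, C7, C3a′ and C7a′ stay untouched and the new C3=C8 olefin should form as the Z isomer.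

**Compound list**

1 | cyclobutanone | O=C1CCC1 | starting material
2 | cyclobutanone 2,4,6-triisopropylbenzenesulfonylhydrazone | CC(C)c1cc(C(C)C)c(S(=O)(=O)NN=C2CCC2)c(C(C)C)c1 | intermediate
3 | N-methoxy-N-methylpentanamide | CCCCC(=O)N(C)OC | starting material
4 | cyclobut-1-en-1-yllithium | [Li]C1=CCC1 | intermediate
5 | 1-(cyclobut-1-en-1-yl)pentan-1-one | CCCCC(=O)C1=CCC1 | intermediate
6 | (S)-1-(cyclobut-1-en-1-yl)pentan-1-ol | CCCC[C@H](O)C1=CCC1 | intermediate
7 | prop-2-ynoic acid (propiolic acid) | C#CC(=O)O | starting material
8 | (S)-1-(cyclobut-1-en-1-yl)pentyl prop-2-ynoate | CCCC[C@H](OC(=O)C#C)C1=CCC1 | intermediate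
9 | (S)-3-butyl-4,5-dihydro-2-benzofuran-1(3H)-one, (S)-senkyunolide A | CCCC[C@@H]1OC(=O)C2=C1CCC=C2 | intermediate
10 | tert-butyl[(3-butyl-4,5-dihydro-2-benzofuran-1-yl)oxy]dimethylsilane (silyloxyfuran) | CCCCC1=C2CCC=CC2=C(O[Si](C)(C)C(C)(C)C)O1 | intermediate
11 | 3-bromo-3-butyl-4,5-dihydro-2-benzofuran-1(3H)-one (racemic at C3) | CCCCC1(Br)OC(=O)C2=C1CCC=C2 | intermediate
12 | (Z)-3-butylidene-4,5-dihydro-2-benzofuran-1(3H)-one, (Z)-ligustilide | CCC/C=C1\OC(=O)C2=C1CCC=C2 | intermediate
13 | (3S,6S,7R,3a′R,7a′S) cross-adduct: cyclobutane C6–C7–C3a′–C7a′, H6 and H7 cis, ring A and the upper γ-lactone on the same cyclobutane face, ring B (C6′=C7′) on the other, lower unit a 3-butyl butenolide with butyl anti to the cyclobutane, upper unit a (Z)-butylidene lactone | CCCC[C@@H]1OC(=O)C2=C1CC[C@H]1[C@@H]2[C@]23CCC=C[C@]12C(=O)O/C3=C\CCC | intermediate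
14 | 13 with the lower butenolide as its 1-(tert-butyldimethylsilyloxy)-3-butylfuran | CCCCC1=C2CC[C@H]3[C@@H](C2=C(O[Si](C)(C)C(C)(C)C)O1)[C@]45CCC=C[C@]34C(=O)O/C5=C\CCC | intermediate
15 | 3-bromo derivative of 13 (both C3 epimers) | CCCCC1(Br)OC(=O)C2=C1CC[C@H]1[C@@H]2[C@]23CCC=C[C@]12C(=O)O/C3=C\CCC | intermediate
16 | (6S,7R,3a′R,7a′S)-(Z,Z′)-6.7a′,7.3a′-diligustilide: both units (Z)-butylidene lactones, otherwise as 13 | CCC/C=C1\OC(=O)C2=C1CC[C@H]1[C@@H]2[C@]23CCC=C[C@]12C(=O)O/C3=C\CCC | target

**Count and risks**

Total step count: 8. Longest linear sequence: 8 steps (1 → 2 → 5 → 6 → 8 → 9 → 12 → 13 → 16).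

Steps most likely to fail:

1. Step 7. The excited trienyl lactone may react through its exocyclic C3′=C8′ bond or isomerise about it, and regio- and facial control of the cycloaddition may be poor. Fallback: setting out from 12 alone, direct irradiation of concentrated 12 (the homodimerisation, in which the same head-to-tail [2+2] mode would give racemic 16 without the later desaturation), separation of the cyclodimers on silica and of the enantiomers of 16 by preparative chromatography on a chiral stationary phase. This comes back to the route at 16 and makes no new compound.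

2. Step 5. The carbene may be deactivated by the electron-poor terminal alkyne, or may fail to open the trisubstituted cyclobutene intramolecularly, so that oligomers form. Fallback: setting out from 6, ethenolysis of the cyclobutene (second-generation Grubbs catalyst [RuCl2(PCy3)(H2IMes)(=CHPh)], ethylene, CH2Cl2, rt) would give (S)-5-methylidenedec-1-en-6-ol F1. Esterification with 7 as in step 4 would give (S)-5-methylidenedec-1-en-6-yl prop-2-ynoate F2. Ring-closing enyne metathesis onto the 1,1-disubstituted olefin under ethylene would give (S)-4-(but-3-en-1-yl)-5-butyl-3-ethenylfuran-2(5H)-one F3, and ring-closing diene metathesis of F3 closes the cyclohexadiene and comes back to the route at 9.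

3. Step 8. The bromination may lose chemoselectivity (attack on the enol-lactone olefin of the upper unit) and the product may degrade under base. Fallback: setting out from 13, silylation to 14 as in step 8, oxidation of the silyloxyfuran with dimethyldioxirane (acetone, −78 °C) to the 3-hydroxy lactone of 13 F4, and acid-catalysed dehydration (cat. TsOH, benzene, rt → 40 °C) comes back to the route at 16.

**Further compounds**

F0 | step 7 | none | none
F1 | step 5 | (S)-5-methylidenedec-1-en-6-ol | CCCC[C@H](O)C(=C)CCC=C
F2 | step 5 | (S)-5-methylidenedec-1-en-6-yl prop-2-ynoate | CCCC[C@H](OC(=O)C#C)C(=C)CCC=C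
F3 | step 5 | (S)-4-(but-3-en-1-yl)-5-butyl-3-ethenylfuran-2(5H)-one | CCCC[C@@H]1OC(=O)C(C=C)=C1CCC=C
F4 | step 8 | 3-hydroxy lactone of 13: (6S,7R,3a′R,7a′S)-3-butyl-3-hydroxy-3,8-dihydro-(Z′)-6.7a′,7.3a′-diligustilide (both C3 epimers) | CCCCC1(O)OC(=O)C2=C1CC[C@H]1[C@@H]2[C@]23CCC=C[C@]12C(=O)O/C3=C\CCC
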